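**Retrosynthetic overview**
- The acetoxy lactol and the C15 aldehyde of 35 come from the bridged γ-lactone 30 (C16 to O11), which comes from the C11 ketone and the C13 ester of 28. The gem-dimethyl group is grown from a C4 ketone.
- Key disconnection: C8–C9 and C5–C6 together, so that rings C and B arise from the monocyclic keto-enal 23 by a Michael/aldol-condensation cascade (formal [3+3]).
- Enabling feature: the quaternary C10 is flanked by C5 (ring A) and C9. With carbonyls at C4 and at C11 (the C11 oxygen is native) both are inner α-carbons of a 1,5-diketone, and C6(=O)–C7=C8 is a 1,3-dielectrophile whose β-carbon C8 already carries C17 and C14.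
- 23 is assembled from the ring-A bromoketone 9 (C10 by Cu-catalysed asymmetric conjugate addition) and the malonate 20 (C14 by iminium-catalysed Michael addition, C6–C7 by aldol condensation).
- Ring order: A (preformed), then C and B in one operation, then the γ-lactone bridge, then the lactol acetate.

Key step: step 14

Remark: atoms are numbered as in the spongian skeleton (C1–C10 rings A/B with C20 on C10; C11–C14 ring C; C15 formyl, C16 acetal and C17 oxymethylene carbons; C18/C19 on C4), and β is the face of C20. Catalyst and ligand antipodes are chosen to give the configurations drawn.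

Step 1
Reactants: 1 3-ethoxycyclohex-2-en-1-one; 2 allylmagnesium bromide
Product: 3 3-(prop-2-en-1-yl)cyclohex-2-en-1-one
Conditions: THF, 0 °C; then 1 M HCl, 0 °C
Reagents that add atoms: allylmagnesium bromide, C=CC[Mg]Br
Why: 1,2-Addition of the Grignard reagent to the vinylogous ester followed by acid hydrolysis with allylic transposition (Stork–Danheiser sequence) should give the 3-substituted enone, with no stereocenter formed.

Step 2
Reactants: 3 3-(prop-2-en-1-yl)cyclohex-2-en-1-one; 4 trimethylaluminium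
Product: 5 (R)-3-methyl-3-(prop-2-en-1-yl)cyclohexan-1-one
Conditions: Me3Al, CuTC (2 mol %), chiral BINOL-derived phosphoramidite ligand (4 mol %, antipode giving (R)-5), Et2O, −30 °C
Reagents that add atoms: trimethylaluminium, C[Al](C)C
Why: Copper-catalysed asymmetric conjugate addition of Me3Al to a 3-substituted cyclohexenone should create the quaternary stereocenter C10, the ligand antipode being chosen so that methyl adds to the enone face that gives the (R) ketone.

Step 3
Reactants: 5 (R)-3-methyl-3-(prop-2-en-1-yl)cyclohexan-1-one; 6 N-bromosuccinimide; 7 water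
Product: 8 3-(3-bromo-2-hydroxypropyl)-3-methylcyclohexan-1-one (quaternary centre as in 5; carbinol epimers)
Conditions: NBS, DMSO/H2O, 0 °C
Reagents that add atoms: N-bromosuccinimide, O=C1CCC(=O)N1Br; water, O
Why: Bromohydrin formation (bromonium ion opened by water at the more substituted carbon) should place oxygen on the future C11 and bromine on C12, and the new carbinol centre is removed in step 4.

Step 4
Reactants: 8 3-(3-bromo-2-hydroxypropyl)-3-methylcyclohexan-1-one
Product: 9 3-(3-bromo-2-oxopropyl)-3-methylcyclohexan-1-one (quaternary centre as in 5)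
Conditions: Dess–Martin periodinane, CH2Cl2, rt
Reagents that add atoms: none
Why: Dess–Martin oxidation of the secondary alcohol should give the bromomethyl ketone without touching the ring ketone or the C–Br bond.

Step 5
Reactants: 10 (E)-but-2-ene-1,4-diol; 11 tert-butyl(chloro)diphenylsilane
Product: 12 (E)-4-{[tert-butyl(diphenyl)silyl]oxy}but-2-en-1-ol
Conditions: NaH (1.0 equiv), THF, 0 °C; then TBDPSCl, rt
Reagents that add atoms: tert-butyl(chloro)diphenylsilane, CC(C)(C)[Si](Cl)(c1ccccc1)c1ccccc1
Why: Monodeprotonation of the symmetric diol and silylation of the monosodium alkoxide should give the monosilyl ether.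

Step 6
Reactants: 12 (E)-4-{[tert-butyl(diphenyl)silyl]oxy}but-2-en-1-ol
Product: 13 (E)-4-{[tert-butyl(diphenyl)silyl]oxy}but-2-enal
Conditions: MnO2, CH2Cl2, rt
Reagents that add atoms: none
Why: Manganese dioxide should oxidise the allylic alcohol selectively to the (E)-enal.

Step 7
Reactants: 13 (E)-4-{[tert-butyl(diphenyl)silyl]oxy}but-2-enal; 14 dimethyl malonate
Product: 15 dimethyl (S)-2-[1-{[tert-butyl(diphenyl)silyl]oxy}-4-oxobutan-2-yl]malonate
Conditions: (R)-2-{bis[3,5-bis(trifluoromethyl)phenyl][(trimethylsilyl)oxy]methyl}pyrrolidine (10 mol %), EtOH, 0 °C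
Reagents that add atoms: dimethyl malonate, COC(=O)CC(=O)OC
Why: Iminium-catalysed enantioselective Michael addition of a malonate to an enal with a diarylprolinol silyl ether should set C14, because the silyloxydiarylmethyl group shields one face of the (E)-iminium ion and the nucleophile adds to the open Re face of the β-carbon, which corresponds to (S).

Step 8
Reactants: 15 dimethyl (S)-2-[1-{[tert-butyl(diphenyl)silyl]oxy}-4-oxobutan-2-yl]malonate; 16 2,2-dimethoxyacetaldehyde
Product: 17 dimethyl 2-[(E)-1-{[tert-butyl(diphenyl)silyl]oxy}-3-formyl-5,5-dimethoxypent-3-en-2-yl]malonate (C2 of the chain as in 15)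
Conditions: 16 (60% aq.), the (R)-pyrrolidine catalyst of step 7 (20 mol %), PhCO2H (20 mol %), toluene, rt → 40 °C
Reagents that add atoms: 2,2-dimethoxyacetaldehyde, COC(OC)C=O
Why: Enamine-mediated crossed aldol condensation of the α-methylene aldehyde with the non-enolisable glyoxal monoacetal should give the (E)-2-alkylidene aldehyde, and use of the same chiral amine keeps any retro-Michael/Michael equilibration at C14 under catalyst control.

Step 9
Reactants: 17 dimethyl 2-[(E)-1-{[tert-butyl(diphenyl)silyl]oxy}-3-formyl-5,5-dimethoxypent-3-en-2-yl]malonate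
Product: 18 dimethyl 2-[(E)-1-{[tert-butyl(diphenyl)silyl]oxy}-3-(hydroxymethyl)-5,5-dimethoxypent-3-en-2-yl]malonate
Conditions: NaBH4, CeCl3·7H2O, MeOH, −40 °C
Reagents that add atoms: none
Why: Luche 1,2-reduction should convert the enal into the allylic alcohol without reducing the esters or the C=C bond.

Step 10
Reactants: 18 dimethyl 2-[(E)-1-{[tert-butyl(diphenyl)silyl]oxy}-3-(hydroxymethyl)-5,5-dimethoxypent-3-en-2-yl]malonate; 19 3-methylbutanoyl chloride
Product: 20 dimethyl 2-[(E)-1-{[tert-butyl(diphenyl)silyl]oxy}-5,5-dimethoxy-3-{[(3-methylbutanoyl)oxy]methyl}pent-3-en-2-yl]malonate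
Conditions: pyridine, DMAP (cat.), CH2Cl2, 0 °C
Reagents that add atoms: 3-methylbutanoyl chloride, CC(C)CC(=O)Cl
Why: DMAP-catalysed acylation of the primary allylic alcohol should install the 3-methylbutanoate that the target carries on C17.

Step 11
Reactants: 20 dimethyl 2-[(E)-1-{[tert-butyl(diphenyl)silyl]oxy}-5,5-dimethoxy-3-{[(3-methylbutanoyl)oxy]methyl}pent-3-en-2-yl]malonate; 9 3-(3-bromo-2-oxopropyl)-3-methylcyclohexan-1-one
Product: 21 dimethyl 2-[the pentenyl arm of 20]-2-[3-(1-methyl-3-oxocyclohexyl)-2-oxopropyl]malonate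
Conditions: Cs2CO3, DMF, 0 °C → rt
Reagents that add atoms: bromoketone 9, O=C1CCC[C@](C)(CC(=O)CBr)C1
Why: SN2 alkylation of the soft malonate anion by the α-bromo ketone should join the two fragments through the C12–C13 bond, the carbonate being too weak a base to enolise the ketones.

Step 12
Reactants: 21 dimethyl 2-[the pentenyl arm of 20]-2-[3-(1-methyl-3-oxocyclohexyl)-2-oxopropyl]malonate
Product: 22 methyl 2-[the pentenyl arm of 20]-5-(1-methyl-3-oxocyclohexyl)-4-oxopentanoate (C13 epimers)
Conditions: LiCl, H2O, DMSO, 150 °C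
Reagents that add atoms: none
Why: Krapcho dealkoxycarbonylation (chloride attack on the methyl ester, decarboxylation, protonation) should remove one malonate ester and leave the C13 monoester as a mixture of epimers that is funnelled in step 17.

Step 13
Reactants: 22 methyl 2-[the pentenyl arm of 20]-5-(1-methyl-3-oxocyclohexyl)-4-oxopentanoate; 7 water
Product: 23 keto-enal: methyl 2-[(E)-1-{[tert-butyl(diphenyl)silyl]oxy}-3-{[(3-methylbutanoyl)oxy]methyl}-5-oxopent-3-en-2-yl]-5-(1-methyl-3-oxocyclohexyl)-4-oxopentanoate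
Conditions: PPTS (cat.), acetone/H2O, rt
Reagents that add atoms: water, O
Why: The α,β-unsaturated dimethyl acetal ionises readily under mild acid and should hydrolyse to the (E)-enal while the silyl ether and the esters survive.

Step 14
Reactants: 23 keto-enal
Product: 25 tricyclic enone (4,11-dioxo; C5=C6; 8β-CH2O-isovalerate; 9α-H; 10β-CH3; 13-CO2Me epimers; 14β-CH2OTBDPS), via keto-aldehyde 24 (not isolated)
Conditions: pyrrolidine (0.5 equiv), AcOH (0.5 equiv), toluene (0.01 M), 25 → 70 °C
Reagents that add atoms: none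
Why: Pyrrolidinium acetate converts the enal into its iminium ion, the enol of the C11 ketone adds through C9 to C8 (intramolecular Michael addition) to give 24, and the C6 aldehyde thus released is attacked through C5 by the enamine or enol of the ring-A ketone, after which loss of water gives the C5=C6 enone 25. The closest known reaction type is the amine-mediated Michael/aldol-condensation (Robinson-type) annulation, run here as an intramolecular iminium–enamine cascade. Ring C closes 6-exo-trig (C9 onto the exocyclic C8=C7) and ring B closes 6-(enolexo)-exo-trig onto C6 followed by E1cB dehydration. C8 is controlled by the existing C14 centre through a chair-like transition state in which the CH2OTBDPS group on C14, the ester on C13 and the iminium-bearing arm (C7) are equatorial and the acyloxymethyl group (C17) is axial, which places C17 cis to C15; C9 is α to the C11 carbonyl and should equilibrate to the trans B/C arrangement (H9 anti to C17), and C5 and C6 stay sp2. The step needs C9 and not C12 to attack C8, and C5 and not C12, C13 or C7 to condense with C6: only C9 gives a six-membered ring, and only the C5 aldol can dehydrate, because every other aldol is a bridged ketol that would need a bridgehead double bond, so the reversible side equilibria should drain into 25.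

Step 15
Reactants: 25 tricyclic enone
Product: 26 trans-fused 4,11-diketone (5α-H)
Conditions: H2 (1 atm), 10% Pd/C, EtOAc, rt
Reagents that add atoms: none
Why: Heterogeneous hydrogenation of the enone C=C should deliver hydrogen to the α-face, away from the β-axial C20 methyl and C17 oxymethylene groups, to give the 5α-H trans-fused ketone, and C5 stays correctable by base equilibration because it is α to the C4 carbonyl.

Step 16
Reactants: 26 trans-fused 4,11-diketone; 27 dimethylzinc
Product: 28 4,4-dimethyl 11-ketone (methyl ester at C13; C13 epimers)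
Conditions: Me2Zn (3 equiv), TiCl4 (3 equiv) [Me2TiCl2 formed in situ], CH2Cl2, −40 → 0 °C
Reagents that add atoms: dimethylzinc, C[Zn]C
Why: Titanium-mediated geminal dimethylation of a ketone (methyl addition, ionisation of the titanium alkoxide, second methyl transfer) should convert the C4 carbonyl into the gem-dimethyl group, the C11 ketone being shielded by C20, C17 and the neighbouring quaternary centres as 11-oxo groups in steroids are.

Step 17
Reactants: 28 4,4-dimethyl 11-ketone
Product: 30 bridged γ-lactone (C16 carbonyl to 11β-oxygen; 13α-H), via hydroxy ester 29 (not isolated)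
Conditions: NaBH4, THF/MeOH, 0 → 40 °C; aqueous work-up; then DBU, toluene, 90 °C
Reagents that add atoms: none
Why: Hydride should attack the C11 ketone from the open α-face to give the axial 11β-alcohol, and DBU then epimerises C13 so that the ester in the axial position is trapped by the 1,3-diaxial hydroxyl as the bridged γ-lactone, which fixes C11 and C13.

Step 18
Reactants: 30 bridged γ-lactone; 31 acetic anhydride
Product: 33 16-acetoxy lactol (exo acetate), via lactol 32 (not isolated)
Conditions: DIBAL-H (1.1 equiv), CH2Cl2, −78 °C; Rochelle salt work-up; then Ac2O, pyridine, DMAP, CH2Cl2, 0 °C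
Reagents that add atoms: acetic anhydride, CC(=O)OC(C)=O
Why: Half-reduction of the strained γ-lactone with DIBAL-H at −78 °C should be faster than attack on the hindered neopentyl-type ester, and the equilibrating lactol anomers should be acetylated on the less hindered exo face, away from the C17 group, which sets C16.

Step 19
Reactants: 33 16-acetoxy lactol
Product: 34 primary alcohol at C15
Conditions: HF·pyridine, pyridine, THF, 0 °C → rt
Reagents that add atoms: none
Why: Buffered fluoride should cleave the primary silyl ether while the anomeric acetate and the ester survive.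

Step 20
Reactants: 34 primary alcohol at C15
Product: 35 CNP0331370.1
Conditions: Dess–Martin periodinane, pyridine, CH2Cl2, 0 °C
Reagents that add atoms: none
Why: Dess–Martin oxidation under buffered conditions should give the C15 aldehyde without epimerising C14, where the formyl group is equatorial.

**Compound list**
1 | 3-ethoxycyclohex-2-en-1-one | CCOC1=CC(=O)CCC1 | starting material
2 | allylmagnesium bromide | C=CC[Mg]Br | starting material
3 | 3-(prop-2-en-1-yl)cyclohex-2-en-1-one | C=CCC1=CC(=O)CCC1 | intermediate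
4 | trimethylaluminium | C[Al](C)C | starting material
5 | (R)-3-methyl-3-(prop-2-en-1-yl)cyclohexan-1-one | O=C1CCC[C@](C)(CC=C)C1 | intermediate
6 | N-bromosuccinimide | O=C1CCC(=O)N1Br | starting material
7 | water | O | starting material
8 | 3-(3-bromo-2-hydroxypropyl)-3-methylcyclohexan-1-one (quaternary centre as in 5; carbinol epimers) | O=C1CCC[C@](C)(CC(O)CBr)C1 | intermediate
9 | 3-(3-bromo-2-oxopropyl)-3-methylcyclohexan-1-one (quaternary centre as in 5) | O=C1CCC[C@](C)(CC(=O)CBr)C1 | intermediate
10 | (E)-but-2-ene-1,4-diol | OC/C=C/CO | starting material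
11 | tert-butyl(chloro)diphenylsilane | CC(C)(C)[Si](Cl)(c1ccccc1)c1ccccc1 | starting material
12 | (E)-4-{[tert-butyl(diphenyl)silyl]oxy}but-2-en-1-ol | OC/C=C/CO[Si](c1ccccc1)(c1ccccc1)C(C)(C)C | intermediate
13 | (E)-4-{[tert-butyl(diphenyl)silyl]oxy}but-2-enal | O=C/C=C/CO[Si](c1ccccc1)(c1ccccc1)C(C)(C)C | intermediate
14 | dimethyl malonate | COC(=O)CC(=O)OC | starting material
15 | dimethyl (S)-2-[1-{[tert-butyl(diphenyl)silyl]oxy}-4-oxobutan-2-yl]malonate | COC(=O)C(C(=O)OC)[C@@H](CO[Si](c1ccccc1)(c1ccccc1)C(C)(C)C)CC=O | intermediate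
16 | 2,2-dimethoxyacetaldehyde | COC(OC)C=O | starting material
17 | dimethyl 2-[(E)-1-{[tert-butyl(diphenyl)silyl]oxy}-3-formyl-5,5-dimethoxypent-3-en-2-yl]malonate | COC(=O)C(C(=O)OC)[C@@H](CO[Si](c1ccccc1)(c1ccccc1)C(C)(C)C)/C(C=O)=C\C(OC)OC | intermediate
18 | dimethyl 2-[(E)-1-{[tert-butyl(diphenyl)silyl]oxy}-3-(hydroxymethyl)-5,5-dimethoxypent-3-en-2-yl]malonate | COC(=O)C(C(=O)OC)[C@@H](CO[Si](c1ccccc1)(c1ccccc1)C(C)(C)C)/C(CO)=C\C(OC)OC | intermediate
19 | 3-methylbutanoyl chloride | CC(C)CC(=O)Cl | starting material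
20 | dimethyl 2-[(E)-1-{[tert-butyl(diphenyl)silyl]oxy}-5,5-dimethoxy-3-{[(3-methylbutanoyl)oxy]methyl}pent-3-en-2-yl]malonate | COC(=O)C(C(=O)OC)[C@@H](CO[Si](c1ccccc1)(c1ccccc1)C(C)(C)C)/C(COC(=O)CC(C)C)=C\C(OC)OC | intermediate
21 | dimethyl 2-[the pentenyl arm of 20]-2-[3-(1-methyl-3-oxocyclohexyl)-2-oxopropyl]malonate | O=C1CCC[C@](C)(CC(=O)CC(C(=O)OC)(C(=O)OC)[C@@H](CO[Si](c2ccccc2)(c2ccccc2)C(C)(C)C)/C(COC(=O)CC(C)C)=C\C(OC)OC)C1 | intermediate
22 | methyl 2-[the pentenyl arm of 20]-5-(1-methyl-3-oxocyclohexyl)-4-oxopentanoate (C13 epimers) | O=C1CCC[C@](C)(CC(=O)CC(C(=O)OC)[C@@H](CO[Si](c2ccccc2)(c2ccccc2)C(C)(C)C)/C(COC(=O)CC(C)C)=C\C(OC)OC)C1 | intermediate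
23 | keto-enal (acetal of 22 hydrolysed to the C6 aldehyde) | O=C1CCC[C@](C)(CC(=O)CC(C(=O)OC)[C@@H](CO[Si](c2ccccc2)(c2ccccc2)C(C)(C)C)/C(COC(=O)CC(C)C)=C\C=O)C1 | intermediate
24 | keto-aldehyde (ring C closed by the C8–C9 bond; C6 aldehyde free) | O=C1CC(C(=O)OC)[C@@H](CO[Si](c2ccccc2)(c2ccccc2)C(C)(C)C)[C@](COC(=O)CC(C)C)(CC=O)[C@H]1[C@@]1(C)CCCC(=O)C1 | intermediate
25 | tricyclic enone (4,11-dioxo; C5=C6; 8β-CH2O-isovalerate; 9α-H; 10β-CH3; 14β-CH2OTBDPS; 13-CO2Me epimers) | O=C1CC(C(=O)OC)[C@@H](CO[Si](c2ccccc2)(c2ccccc2)C(C)(C)C)[C@]2(COC(=O)CC(C)C)CC=C3C(=O)CCC[C@]3(C)[C@@H]12 | intermediate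
26 | trans-fused 4,11-diketone (5α-H) | O=C1CC(C(=O)OC)[C@@H](CO[Si](c2ccccc2)(c2ccccc2)C(C)(C)C)[C@]2(COC(=O)CC(C)C)CC[C@H]3C(=O)CCC[C@]3(C)[C@@H]12 | intermediate
27 | dimethylzinc | C[Zn]C | starting material
28 | 4,4-dimethyl 11-ketone (13-CO2Me epimers) | O=C1CC(C(=O)OC)[C@@H](CO[Si](c2ccccc2)(c2ccccc2)C(C)(C)C)[C@]2(COC(=O)CC(C)C)CC[C@H]3C(C)(C)CCC[C@]3(C)[C@@H]12 | intermediate
29 | 11β-hydroxy ester (13-CO2Me epimers) | O[C@H]1CC(C(=O)OC)[C@@H](CO[Si](c2ccccc2)(c2ccccc2)C(C)(C)C)[C@]2(COC(=O)CC(C)C)CC[C@H]3C(C)(C)CCC[C@]3(C)[C@@H]12 | intermediate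
30 | bridged γ-lactone (C16 carbonyl to 11β-O; 14β-CH2OTBDPS; 8β-CH2O-isovalerate) | O=C1O[C@H]2C[C@@H]1[C@@H](CO[Si](c3ccccc3)(c3ccccc3)C(C)(C)C)[C@]1(COC(=O)CC(C)C)CC[C@H]3C(C)(C)CCC[C@]3(C)[C@@H]21 | intermediate
31 | acetic anhydride | CC(=O)OC(C)=O | starting material
32 | lactol (C16 anomers) | OC1O[C@H]2C[C@@H]1[C@@H](CO[Si](c3ccccc3)(c3ccccc3)C(C)(C)C)[C@]1(COC(=O)CC(C)C)CC[C@H]3C(C)(C)CCC[C@]3(C)[C@@H]21 | intermediate
33 | 16-acetoxy lactol with 15-OTBDPS | CC(=O)O[C@H]1O[C@H]2C[C@@H]1[C@@H](CO[Si](c3ccccc3)(c3ccccc3)C(C)(C)C)[C@]1(COC(=O)CC(C)C)CC[C@H]3C(C)(C)CCC[C@]3(C)[C@@H]21 | intermediate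
34 | 16-acetoxy lactol with free 15-OH | CC(=O)O[C@H]1O[C@H]2C[C@@H]1[C@@H](CO)[C@]1(COC(=O)CC(C)C)CC[C@H]3C(C)(C)CCC[C@]3(C)[C@@H]21 | intermediate
35 | CNP0331370.1 | CC(=O)O[C@H]1O[C@H]2C[C@@H]1[C@@H](C=O)[C@]1(COC(=O)CC(C)C)CC[C@H]3C(C)(C)CCC[C@]3(C)[C@@H]21 | target

**Step count**
Total: 20 steps. Longest linear sequence: 16 steps (10 to 35, steps 5–20); steps 1–4 form the second branch, which joins at step 11.

**Three steps most likely to fail**

Step 14. The Michael closure may show poor facial selectivity at C8. The enal may also isomerise by γ-deprotonation (dienamine formation) before the hindered C9 adds to the fully substituted C8. Fallback, from 18 back to 30: a lactone tether fixes C8 by ring constraint. The allylic alcohol 18 is lactonised onto one malonate ester (DBU, toluene, 60 °C) to the δ-lactone ester F1. F1 is C-alkylated with 9 (Cs2CO3, DMF) to the lactone keto ester F2 and demethoxycarbonylated (LiCl, wet DMSO) to the trans-disubstituted δ-lactone F3, whose C13 centre equilibrates to trans. Acetal hydrolysis (PPTS, aqueous acetone) gives the lactone enal F4. The same amine-mediated cascade now has to bridge C13 and C8 across the lactone, so the configuration at C8 follows from C14 and C13, giving the bridged lactone enone F5. Hydrogenation gives the bridged lactone diketone F6 and gem-dimethylation the bridged lactone ketone F7, as in steps 15 and 16. NaBH4 then reduces the C11 ketone from the exo face, and the endo 11β-alkoxide opens the δ-lactone by translactonisation to the hydroxy γ-lactone F8. Acylation of F8 with 19 (pyridine, DMAP) gives 30.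

Step 16. Ionisation at C4, next to the C5–H bond and the quaternary C10, may lead to elimination or Wagner–Meerwein shifts, and the titanium reagent may also attack the C11 ketone or the silyl ether. Fallback, from 26 back to 28: Wittig methylenation (Ph3P=CH2, THF), to which the hindered C11 ketone should be inert, gives the 4-methylene compound F9. Simmons–Smith cyclopropanation (Et2Zn, CH2I2) gives the spirocyclopropane F10. Hydrogenolysis of the cyclopropane (H2, PtO2, AcOH) opens the bond remote from C4 and gives 28. If the C11 ketone is reduced in the same operation, the material enters step 17 as 29.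

Step 12. At 150 °C the allylic ester or the allylic acetal may be lost or substituted, and the 1,5-diketone may undergo aldol side reactions. Fallback, from 21 back to 28: the decarboxylation is moved to the robust tricycle. The acetal of 21 is hydrolysed (PPTS, aqueous acetone) to the diester enal F11. The cascade of step 14 gives the tricyclic diester enone F12, with the caveat that the axial ester on C13 may lower the selectivity at C8. Hydrogenation gives the diester diketone F13 and gem-dimethylation the 4,4-dimethyl diester F14. Krapcho dealkoxycarbonylation of F14 (LiCl, wet DMSO, 150 °C) then gives 28.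

**Further compounds**
F1 | step 14 | δ-lactone ester (C17–O–C16 lactone; CO2Me on C13) | COC(=O)C1[C@@H](CO[Si](c2ccccc2)(c2ccccc2)C(C)(C)C)/C(=C\C(OC)OC)COC1=O
F2 | step 14 | lactone keto ester (C13 quaternary) | O=C1CCC[C@](C)(CC(=O)CC2(C(=O)OC)[C@@H](CO[Si](c3ccccc3)(c3ccccc3)C(C)(C)C)/C(=C\C(OC)OC)COC2=O)C1
F3 | step 14 | trans-disubstituted δ-lactone acetal | O=C1CCC[C@](C)(CC(=O)C[C@@H]2[C@@H](CO[Si](c3ccccc3)(c3ccccc3)C(C)(C)C)/C(=C\C(OC)OC)COC2=O)C1
F4 | step 14 | lactone enal | O=C1CCC[C@](C)(CC(=O)C[C@@H]2[C@@H](CO[Si](c3ccccc3)(c3ccccc3)C(C)(C)C)/C(=C\C=O)COC2=O)C1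
F5 | step 14 | bridged lactone enone (rings B and C closed) | O=C1C[C@@H]2[C@@H](CO[Si](c3ccccc3)(c3ccccc3)C(C)(C)C)[C@]3(COC2=O)CC=C4C(=O)CCC[C@]4(C)[C@@H]13
F6 | step 14 | bridged lactone diketone (5α-H) | O=C1C[C@@H]2[C@@H](CO[Si](c3ccccc3)(c3ccccc3)C(C)(C)C)[C@]3(COC2=O)CC[C@H]4C(=O)CCC[C@]4(C)[C@@H]13
F7 | step 14 | bridged lactone 4,4-dimethyl ketone | O=C1C[C@@H]2[C@@H](CO[Si](c3ccccc3)(c3ccccc3)C(C)(C)C)[C@]3(COC2=O)CC[C@H]4C(C)(C)CCC[C@]4(C)[C@@H]13
F8 | step 14 | hydroxy γ-lactone (free C17–OH) | O=C1O[C@H]2C[C@@H]1[C@@H](CO[Si](c3ccccc3)(c3ccccc3)C(C)(C)C)[C@]1(CO)CC[C@H]3C(C)(C)CCC[C@]3(C)[C@@H]21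
F9 | step 16 | 4-methylene compound | O=C1CC(C(=O)OC)[C@@H](CO[Si](c2ccccc2)(c2ccccc2)C(C)(C)C)[C@]2(COC(=O)CC(C)C)CC[C@H]3C(=C)CCC[C@]3(C)[C@@H]12
F10 | step 16 | spirocyclopropane at C4 | O=C1CC(C(=O)OC)[C@@H](CO[Si](c2ccccc2)(c2ccccc2)C(C)(C)C)[C@]2(COC(=O)CC(C)C)CC[C@H]3C4(CC4)CCC[C@]3(C)[C@@H]12
F11 | step 12 | diester enal | O=C1CCC[C@](C)(CC(=O)CC(C(=O)OC)(C(=O)OC)[C@@H](CO[Si](c2ccccc2)(c2ccccc2)C(C)(C)C)/C(COC(=O)CC(C)C)=C\C=O)C1
F12 | step 12 | tricyclic diester enone | O=C1CC(C(=O)OC)(C(=O)OC)[C@@H](CO[Si](c2ccccc2)(c2ccccc2)C(C)(C)C)[C@]2(COC(=O)CC(C)C)CC=C3C(=O)CCC[C@]3(C)[C@@H]12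
F13 | step 12 | tricyclic diester diketone (5α-H) | O=C1CC(C(=O)OC)(C(=O)OC)[C@@H](CO[Si](c2ccccc2)(c2ccccc2)C(C)(C)C)[C@]2(COC(=O)CC(C)C)CC[C@H]3C(=O)CCC[C@]3(C)[C@@H]12
F14 | step 12 | 4,4-dimethyl diester ketone | O=C1CC(C(=O)OC)(C(=O)OC)[C@@H](CO[Si](c2ccccc2)(c2ccccc2)C(C)(C)C)[C@]2(COC(=O)CC(C)C)CC[C@H]3C(C)(C)CCC[C@]3(C)[C@@H]12
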